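## Structural features

The target is one fully substituted tetrahydrofuran. O1 is flanked by two benzylic carbons: C2 carries a 4-hydroxy-3,5-dimethoxyphenyl (syringyl) ring and C5 a 3,4,5-trimethoxyphenyl ring, while C3 and C4 each carry a hydroxymethyl group. The four ring carbons are contiguous stereocentres, (2R,3S,4S,5R), and every neighbouring pair is trans, so the target is the most relaxed diastereomer of its series. The two aryl groups differ only in the para oxygen substituent (OH against OMe), so the core is nearly C2-symmetric, yet the halves must be introduced separately and in the absolute sense. Both ring C–O bonds are benzylic ethers of electron-rich arenes: they ionise under acid, can be hydrogenolysed, and the free phenol para to C2 opens a quinone-methide pathway. The 1,4-diol can also recapture a benzylic cation. The real difficulty is absolute control of four adjacent centres while the two near-identical aryl rings stay differentiated, without ever exposing C2–O1 or C5–O1 to ionising or reductive conditions. The key step uses the C2–H bond, which is benzylic to the syringyl ring, α to O1 and 1,5 to C3. A carbene at C3, stabilised by the ester that later becomes the C3 carbinol carbon, can therefore form C2–C3 and close the ring O1–C2–C3–C4–C5. Because C3 is then α to an ester it can be equilibrated, so only C2 has to be chosen in the insertion itself.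

## Logic of the disconnections

21 ⇒ 20. Two O–Si bonds are cut (aryl O–Si and the C4 CH2O–Si); no skeletal bond changes. Both masks fall to fluoride in one operation, so the last step is neither acidic nor reductive towards the two benzylic C–O bonds. The gain is that the free phenol and the diol appear only at the very end. The forward step needs buffered fluoride so that the phenoxide is protonated at once.

20 ⇒ 19. The C3 carbinol carbon is raised to the ester oxidation level. The ester makes C3–H acidic, which allows equilibration, and is the acceptor group a carbenoid at C3 needs. C3 therefore no longer has to be set kinetically. The forward step must reduce a hindered tert-butyl ester without disturbing the silyl ethers.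

19 ⇒ 17. The C2–C3 bond is cut. C2–H is doubly activated and 1,5 to C3, so one ring, one C–C bond and two stereocentres disappear, leaving an acyclic chain that carries only C4 and C5. The forward step must insert into that bond rather than undergo 1,2-hydride migration from C4, must pick one of two diastereotopic hydrogens, and must be followed by equilibration of C3 through 18.

17 ⇒ 15. The C3=N2 bond is cut. The diazo group is placed last because it is the least stable function of the route. The forward step has to activate a plain ester methylene (through 16) without touching C4, C5 or the silyl ethers.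

15 ⇒ 14. The primary O–Si bond is cut. The silyl ether is needed because a free γ-hydroxyl would lactonise onto the ester, and a lactone would later force a cis ring fusion at C3/C4. The forward silylation must follow the reduction without delay.

14 ⇒ 13. The C4 carbinol carbon is traced back to the imide carbonyl (the C–N bond to the auxiliary). The auxiliary thus leaves in the same step that delivers the correct oxidation level. The forward reduction must select the imide over the tert-butyl ester.

13 ⇒ 12 + 4. The O1–C2 ether bond is cut. This brings in the second aryl ring as an electrophilic benzyl donor on the existing C5 oxygen, which differentiates the two arenes and leaves C5 untouched. The forward etherification must be non-basic (retro-aldol) and only mildly acidic (tert-butyl ester, electron-rich benzylic carbinol).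

12 ⇒ 8 + 9. The C4–C5 bond is cut. An auxiliary-controlled syn-aldol sets both lasting stereocentres at once from two achiral partners, and the syn adduct becomes 4,5-trans on the ring. The forward step must enolise the imide and not the ester, and needs the (R)-configured auxiliary.

8 ⇒ 5 + 6. The N–acyl bond is cut. This gives a commercial half-ester and a commercial auxiliary. The forward step must activate only the free acid terminus.

4 ⇒ 3. The O–C(=NH) bond is cut. The imidate is simply the activated form of the benzylic alcohol. It must be made and used without acid contact.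

3 ⇒ 2. The benzylic C–H bond is cut (alcohol back to aldehyde). The forward step is a simple hydride reduction that the aryl silyl ether must survive.

2 ⇒ 1. The aryl O–Si bond is cut. The phenol is masked from the outset by a group that withstands every later step and leaves with fluoride.

## Other disconnections considered

Alternative 1: The cut removes the two exocyclic bonds C4–CH2 and C3–CH2. The ring carbons remain as the butenolide (R)-5-(3,4,5-trimethoxyphenyl)furan-2(5H)-one A1, whose carbonyl carbon is the later C2.
- Forward key step: a silylmethyl Grignard reagent would add 1,4 under CuBr·SMe2 (monovalent copper) catalysis anti to the C5 aryl group. The enolate would then be alkylated by a benzyloxymethyl chloride anti to the new C4 substituent, giving the trans,trans lactone A2.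
- In its favour: both hydroxymethyl carbons arrive in one flask. C3 and C4 are set kinetically by plain steric control on a rigid ring from a single centre. The silylmethyl group is a carbinol masked for Tamao oxidation and distinct from the benzyloxymethyl group. No diazo compound or rhodium is needed.
- Against it here: the γ-hydrogen of A1 is benzylic and vinylogously acidic, so a basic organometallic can erode the only source of absolute configuration. The magnesium enolate alkylates sluggishly, and the alkylating agent is a potent carcinogen. The syringyl ring must still be added to the lactone carbonyl of A2 and the lactol reduced with a silane and a Lewis acid, so C2 is set last under conditions that can ionise C5–O1.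
- Comparison: on C3 and C4 this plan is the better one (kinetic anti,anti control, no equilibration). On C2 it is no safer than the carbenoid plan, and it exposes a finished bis-benzylic ether to a Lewis acid and then to hydrogenolysis, which the chosen route avoids. On step economy the two are about equal once A1 has been secured in enantioenriched form.

Alternative 2: The cut is O1–C5, read as a retro-Baeyer–Villiger step. It contracts the lactone A4 to the all-trans cyclobutanone (2R,3S,4S)-3,4-bis(benzyloxymethyl)-2-(3,4,5-trimethoxyphenyl)cyclobutanone A3.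
- Forward key step: a buffered peracid adds to the strained ketone and the aryl-bearing carbon migrates to oxygen with retention, giving A4.
- In its favour: the migration is stereospecific, and the benzylic electron-rich carbon has the higher migratory aptitude, so neither regiochemistry nor configuration at C5 is in doubt. C3, C4 and C5 are arranged on a rigid four-membered template whose aryl-bearing carbon can be epimerised to the trans arrangement. Both carbinols are already at the alcohol oxidation level.
- Against it here: the burden moves to A3 as a single enantiomer. A ketene or keteniminium (2+2) cycloaddition with an (E)-1,4-dialkoxybut-2-ene gives the racemate unless an auxiliary or a resolution is added, and such unactivated 1,2-disubstituted alkenes are poor partners. The peracid meets a very electron-rich arene. As in alternative 1, C2 and its aryl group are still missing after the key step.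
- Comparison: mechanistically this key step is more predictable than a C–H insertion that must choose between two hydrogens, and on that point the alternative is the better. Structurally it solves only the half of the molecule that the aldol of the chosen route already solves reliably, and it leaves C2 to a late Lewis-acid reduction. In step count it is roughly equal, but only if an efficient asymmetric entry to A3 exists.

Alternative 3: Two ring bonds, O1–C2 and C3–C4, are cut together. The fragments are the vinyl epoxide (2S,3S)-2-(3,4,5-trimethoxyphenyl)-3-vinyloxirane A5 and the arylidene malonate dimethyl 2-[4-(benzyloxy)-3,5-dimethoxybenzylidene]malonate A6.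
- Forward key step: zerovalent palladium from Pd2(dba)3 and a bisphosphine ionises A5 to a π-allyl complex that carries the C5 alkoxide. Oxa-Michael addition to A6 forms O1–C2, and the malonate carbanion closes on the internal allyl terminus (C3–C4) to give the vinyl tetrahydrofuran A7.
- In its favour: it is the most convergent plan. Both differentiated aryl fragments and all ring atoms are joined in one catalytic step from fragments that need one or two steps each. C3 is not stereogenic in A7 and can be set trans on dealkoxycarbonylation. On step economy (about eight to nine steps in all) it is better than the chosen route.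
- Against it here: one step must control the regiochemistry of allyl capture, the 4,5 relationship and the 2,5 relationship, the last through a reversible oxa-Michael addition to a deactivated, electron-rich acceptor. The benzylic alkoxide of the π-allyl intermediate can instead collapse to a ketone by hydride shift. The later dealkoxycarbonylation at high temperature acts on a β-alkoxy diester that can ring-open. The vinyl group must be cleaved oxidatively next to two electron-rich arenes before a final hydrogenolysis.
- Comparison: structurally it differentiates the aryl rings as well as the chosen plan (equal). Mechanistically it concentrates more simultaneous selectivity demands in one step, whereas the chosen plan fixes C4/C5 by an auxiliary aldol and asks the catalytic step for a single centre. The chosen plan is longer, but each of its stereocentres has either a reliable kinetic origin or a thermodynamic safety net.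

Key step: step 10

Remarks on the chemistry (assumptions):
- The ring numbering O1, C2 (syringyl), C3, C4, C5 (trimethoxyphenyl) is also used for the acyclic intermediates.
- The phenol is carried as a triisopropylsilyl ether and not as a benzyl ether, so that one fluoride treatment ends the synthesis and no hydrogenolysis is run on a tetrahydrofuran with two benzylic C–O bonds.
- The (R)-4-benzyl-oxazolidinone is the antipode that leads to C4 = S and C5 = R. The configurations of 17 and 19 were checked against 21 by CIP analysis and agree (19 is 3R only because the ester outranks C2), and the syn aldol is the correct topicity because a syn adduct places the former acyl carbon and the aryl group trans on the later ring.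
- The kinetic insertion product is assumed to be mainly the C3 epimer 18, which is why a base equilibration is built into step 10.

## Route

Step 1
Reactants: 1 syringaldehyde (4-hydroxy-3,5-dimethoxybenzaldehyde)
Product: 2 3,5-dimethoxy-4-(triisopropylsilyloxy)benzaldehyde
Conditions: TIPSCl, imidazole, DMF, rt
Reagents that add atoms: chlorotriisopropylsilane (TIPSCl), CC(C)[Si](Cl)(C(C)C)C(C)C
Why: O-Silylation of a phenol (silyl chloride activated by imidazole); the acidic syringyl hydroxyl should react despite its two ortho methoxy groups, and the hindered aryl silyl ether should tolerate hydride, amide base, catalytic acid and the carbenoid while staying fluoride-labile.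

Step 2
Reactants: 2 3,5-dimethoxy-4-(triisopropylsilyloxy)benzaldehyde
Product: 3 [3,5-dimethoxy-4-(triisopropylsilyloxy)phenyl]methanol
Conditions: NaBH4, MeOH–THF, 0 °C
Reagents that add atoms: none
Why: Borohydride reduction of an aromatic aldehyde to the benzylic alcohol; the aryl silyl ether should not be attacked at 0 °C.

Step 3
Reactants: 3 [3,5-dimethoxy-4-(triisopropylsilyloxy)phenyl]methanol
Product: 4 3,5-dimethoxy-4-(triisopropylsilyloxy)benzyl 2,2,2-trichloroacetimidate
Conditions: Cl3CCN, DBU (10 mol%), CH2Cl2, 0 °C
Reagents that add atoms: trichloroacetonitrile, N#CC(Cl)(Cl)Cl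
Why: Base-catalysed addition of the alcohol to the nitrile (trichloroacetimidate formation); the imidate would be passed through base-washed silica and used at once, because electron-rich benzyl imidates rearrange to the N-benzyl amide on storage or acid contact.

Step 4
Reactants: 5 4-tert-butoxy-4-oxobutanoic acid; 6 (R)-4-benzyl-1,3-oxazolidin-2-one
Product: 8 tert-butyl 4-[(4R)-4-benzyl-2-oxo-1,3-oxazolidin-3-yl]-4-oxobutanoate, via mixed pivalic anhydride 7 (not isolated)
Conditions: PivCl, Et3N, THF, −20 °C; then 6, LiCl, −20 °C → rt
Reagents that add atoms: none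
Why: N-Acylation of an oxazolidinone through a mixed pivalic anhydride with LiCl activation; the auxiliary should attack the unhindered succinyl carbonyl of 7, and the tert-butyl ester is inert.

Step 5
Reactants: 8 tert-butyl 4-[(4R)-4-benzyl-2-oxo-1,3-oxazolidin-3-yl]-4-oxobutanoate; 9 3,4,5-trimethoxybenzaldehyde
Product: 12 tert-butyl (3R,4R)-3-{[(4R)-4-benzyl-2-oxo-1,3-oxazolidin-3-yl]carbonyl}-4-hydroxy-4-(3,4,5-trimethoxyphenyl)butanoate, via Z-boron enolate 10 (not isolated), via boron aldolate 11 (not isolated)
Conditions: Bu2BOTf, iPr2NEt, CH2Cl2, 0 °C; 9, −78 → 0 °C; then pH 7 buffer, MeOH, H2O2, 0 °C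
Reagents that add atoms: none
Why: Evans syn-aldol reaction: soft enolisation should occur only at the boron-bound imide (the ester α-hydrogens are far less acidic) and give the Z enolate 10, which adds through a closed chair transition state on the face away from the auxiliary benzyl group; with the (R)-auxiliary this sets (3R,4R), the future C4 (S) and C5 (R), in a syn relationship that becomes 4,5-trans on the ring.

Step 6
Reactants: 12 tert-butyl (3R,4R)-3-{[(4R)-4-benzyl-2-oxo-1,3-oxazolidin-3-yl]carbonyl}-4-hydroxy-4-(3,4,5-trimethoxyphenyl)butanoate; 4 3,5-dimethoxy-4-(triisopropylsilyloxy)benzyl 2,2,2-trichloroacetimidate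
Product: 13 tert-butyl (3R,4R)-3-{[(4R)-4-benzyl-2-oxo-1,3-oxazolidin-3-yl]carbonyl}-4-{[3,5-dimethoxy-4-(triisopropylsilyloxy)benzyl]oxy}-4-(3,4,5-trimethoxyphenyl)butanoate
Conditions: TfOH (2 mol%), CH2Cl2–cyclohexane, −20 → 0 °C
Reagents that add atoms: none
Why: Acid-catalysed O-benzylation with a trichloroacetimidate (SN1-type transfer of an electron-rich benzyl cation); the non-basic conditions avoid retro-aldol cleavage, the C5–O bond is not broken so C5 keeps its configuration, and the small acid load at low temperature should spare the tert-butyl ester.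

Step 7
Reactants: 13 tert-butyl (3R,4R)-3-{[(4R)-4-benzyl-2-oxo-1,3-oxazolidin-3-yl]carbonyl}-4-{[3,5-dimethoxy-4-(triisopropylsilyloxy)benzyl]oxy}-4-(3,4,5-trimethoxyphenyl)butanoate
Product: 14 tert-butyl (3S,4R)-4-{[3,5-dimethoxy-4-(triisopropylsilyloxy)benzyl]oxy}-3-(hydroxymethyl)-4-(3,4,5-trimethoxyphenyl)butanoate
Conditions: LiBH4, MeOH (1 equiv), THF, 0 °C
Reagents that add atoms: none
Why: Reductive cleavage of the N-acyl oxazolidinone (hydride attack at the exocyclic imide carbonyl, far more electrophilic than the tert-butyl ester); C4 is not epimerised, auxiliary 6 is recovered, and the γ-hydroxy ester would be silylated without delay to forestall lactonisation.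

Step 8
Reactants: 14 tert-butyl (3S,4R)-4-{[3,5-dimethoxy-4-(triisopropylsilyloxy)benzyl]oxy}-3-(hydroxymethyl)-4-(3,4,5-trimethoxyphenyl)butanoate
Product: 15 tert-butyl (3S,4R)-3-[(tert-butyldimethylsilyloxy)methyl]-4-{[3,5-dimethoxy-4-(triisopropylsilyloxy)benzyl]oxy}-4-(3,4,5-trimethoxyphenyl)butanoate
Conditions: TBSCl, imidazole, CH2Cl2, 0 °C → rt
Reagents that add atoms: tert-butyldimethylsilyl chloride (TBSCl), CC(C)(C)[Si](C)(C)Cl
Why: Silylation of the primary alcohol; the silyl ether blocks lactonisation onto the ester (a lactone would later force a cis ring fusion at C3/C4) and removes an O–H bond that a carbenoid would attack.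

Step 9
Reactants: 15 tert-butyl (3S,4R)-3-[(tert-butyldimethylsilyloxy)methyl]-4-{[3,5-dimethoxy-4-(triisopropylsilyloxy)benzyl]oxy}-4-(3,4,5-trimethoxyphenyl)butanoate
Product: 17 tert-butyl (3S,4R)-3-[(tert-butyldimethylsilyloxy)methyl]-2-diazo-4-{[3,5-dimethoxy-4-(triisopropylsilyloxy)benzyl]oxy}-4-(3,4,5-trimethoxyphenyl)butanoate, via α-trifluoroacetyl ester 16 (not isolated)
Conditions: LiN(iPr)2, THF, −78 °C; CF3CO2CH2CF3, −78 °C; aq. NH4Cl; then 4-AcNHC6H4SO2N3, Et3N, H2O (1 equiv), MeCN, rt
Reagents that add atoms: 4-acetamidobenzenesulfonyl azide, CC(=O)Nc1ccc(cc1)S(=O)(=O)N=[N+]=[N-]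
Why: Claisen-type C-trifluoroacetylation of the ester enolate followed by detrifluoroacetylative (Regitz-type) diazo transfer; the enolate carbon has no leaving group on its β-carbon, C4 and C5 are not acidified, and the sulfonyl azide chosen is the least hazardous of the common transfer reagents.

Step 10
Reactants: 17 tert-butyl (3S,4R)-3-[(tert-butyldimethylsilyloxy)methyl]-2-diazo-4-{[3,5-dimethoxy-4-(triisopropylsilyloxy)benzyl]oxy}-4-(3,4,5-trimethoxyphenyl)butanoate
Product: 19 tert-butyl (2R,3R,4S,5R)-4-[(tert-butyldimethylsilyloxy)methyl]-2-[3,5-dimethoxy-4-(triisopropylsilyloxy)phenyl]-5-(3,4,5-trimethoxyphenyl)tetrahydrofuran-3-carboxylate (all-trans), via C3-epimeric ester 18 (not isolated)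
Conditions: Rh2(S-PTTL)4 (divalent rhodium tetrakis[N-phthaloyl-(S)-tert-leucinate], 1 mol%), toluene, −78 → −40 °C; then KOtBu (0.3 equiv), tBuOH–THF, 0 °C → rt
Reagents that add atoms: none
Why: Loss of N2 from 17 at the divalent rhodium centre should give an electrophilic carbenoid at C3, which takes the hydridic C2–H bond through a concerted, asynchronous three-centre transition state with retention at C2. The closest known reaction type is the dirhodium-carboxylate-catalysed intramolecular 1,5 C–H insertion of α-alkyl-α-diazo esters into benzylic and ether-activated C–H bonds, which gives cyclopentane- and tetrahydrofuran-carboxylates. The ring O1–C2–C3–C4–C5 closes as a 1,5 insertion (a five-membered ring through a six-centre chair-like array that includes rhodium), and because both ether oxygens sit 1,4 to the carbene, oxonium ylide formation would need a four-membered ring and should not compete. C2 is set by the choice between the two diastereotopic benzylic hydrogens: in the favoured array the C2 aryl group and the C4 silyloxymethyl group both turn away from the bulky dirhodium core, which places the syringyl ring anti to the C5 aryl group (2,5-trans, C2 = R), and the chiral phthalimido-carboxylate pocket is expected to reinforce this choice. C3 should emerge from this array mainly as the crowded 2,3-cis-3,4-cis epimer 18, and KOtBu in tBuOH then equilibrates this one acidic centre through the ester enolate to the all-trans ester 19; the ring should stay closed because β-elimination of O1 would be a stereoelectronically poor 5-endo process, and tert-butoxide cannot transesterify a tert-butyl ester. The step needs chemoselectivity over 1,2-hydride migration from C4 (held back by the bulky carboxylate ligands and the low temperature), over attack on the ortho position of the trimethoxyphenyl ring and over insertion into the tert-butyl group; the double activation of C2–H by O1 and by the electron-rich arene is what should make it the fastest site. C4 and C5 are not touched.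

Step 11
Reactants: 19 tert-butyl (2R,3R,4S,5R)-4-[(tert-butyldimethylsilyloxy)methyl]-2-[3,5-dimethoxy-4-(triisopropylsilyloxy)phenyl]-5-(3,4,5-trimethoxyphenyl)tetrahydrofuran-3-carboxylate
Product: 20 {(2R,3S,4S,5R)-4-[(tert-butyldimethylsilyloxy)methyl]-2-[3,5-dimethoxy-4-(triisopropylsilyloxy)phenyl]-5-(3,4,5-trimethoxyphenyl)tetrahydrofuran-3-yl}methanol
Conditions: LiAlH4, THF, 0 °C → rt
Reagents that add atoms: none
Why: Hydride reduction of the tert-butyl ester to the primary alcohol; no stereocentre is α to a carbonyl after this point, ethers and silyl ethers are inert, and premature loss of the aryl silyl group would be harmless because it is removed next.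

Step 12
Reactants: 20 {(2R,3S,4S,5R)-4-[(tert-butyldimethylsilyloxy)methyl]-2-[3,5-dimethoxy-4-(triisopropylsilyloxy)phenyl]-5-(3,4,5-trimethoxyphenyl)tetrahydrofuran-3-yl}methanol
Product: 21 4-[(2R,3S,4S,5R)-3,4-bis(hydroxymethyl)-5-(3,4,5-trimethoxyphenyl)tetrahydrofuran-2-yl]-2,6-dimethoxyphenol
Conditions: TBAF, AcOH, THF, 0 °C → rt
Reagents that add atoms: none
Why: Fluoride-mediated cleavage of both silyl ethers in one operation, buffered with acetic acid so that the liberated phenoxide is protonated at once; no acid, hydrogen or Lewis acid touches the two benzylic C–O bonds, so all four stereocentres should be retained.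

## Compound list

1 | syringaldehyde (4-hydroxy-3,5-dimethoxybenzaldehyde) | COc1cc(C=O)cc(OC)c1O | starting material
2 | 3,5-dimethoxy-4-(triisopropylsilyloxy)benzaldehyde | COc1cc(C=O)cc(OC)c1O[Si](C(C)C)(C(C)C)C(C)C | intermediate
3 | [3,5-dimethoxy-4-(triisopropylsilyloxy)phenyl]methanol | COc1cc(CO)cc(OC)c1O[Si](C(C)C)(C(C)C)C(C)C | intermediate
4 | 3,5-dimethoxy-4-(triisopropylsilyloxy)benzyl 2,2,2-trichloroacetimidate | COc1cc(COC(=N)C(Cl)(Cl)Cl)cc(OC)c1O[Si](C(C)C)(C(C)C)C(C)C | intermediate
5 | 4-tert-butoxy-4-oxobutanoic acid | CC(C)(C)OC(=O)CCC(=O)O | starting material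
6 | (R)-4-benzyl-1,3-oxazolidin-2-one (recovered in step 7) | O=C1N[C@H](Cc2ccccc2)CO1 | starting material
7 | 4-tert-butoxy-4-oxobutanoic pivalic anhydride | CC(C)(C)OC(=O)CCC(=O)OC(=O)C(C)(C)C | intermediate (not isolated)
8 | tert-butyl 4-[(4R)-4-benzyl-2-oxo-1,3-oxazolidin-3-yl]-4-oxobutanoate | CC(C)(C)OC(=O)CCC(=O)N1[C@H](Cc2ccccc2)COC1=O | intermediate
9 | 3,4,5-trimethoxybenzaldehyde | COc1cc(C=O)cc(OC)c1OC | starting material
10 | (Z)-dibutylboron enolate of 8 | CCCCB(CCCC)O/C(=C\CC(=O)OC(C)(C)C)N1[C@H](Cc2ccccc2)COC1=O | intermediate (not isolated)
11 | O-dibutylboryl aldolate of 12, (3R,4R) | CC(C)(C)OC(=O)C[C@@H](C(=O)N1[C@H](Cc2ccccc2)COC1=O)[C@H](c1cc(OC)c(OC)c(OC)c1)OB(CCCC)CCCC | intermediate (not isolated)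
12 | tert-butyl (3R,4R)-3-{[(4R)-4-benzyl-2-oxo-1,3-oxazolidin-3-yl]carbonyl}-4-hydroxy-4-(3,4,5-trimethoxyphenyl)butanoate | CC(C)(C)OC(=O)C[C@@H](C(=O)N1[C@H](Cc2ccccc2)COC1=O)[C@H](c1cc(OC)c(OC)c(OC)c1)O | intermediate
13 | tert-butyl (3R,4R)-3-{[(4R)-4-benzyl-2-oxo-1,3-oxazolidin-3-yl]carbonyl}-4-{[3,5-dimethoxy-4-(triisopropylsilyloxy)benzyl]oxy}-4-(3,4,5-trimethoxyphenyl)butanoate | CC(C)(C)OC(=O)C[C@@H](C(=O)N1[C@H](Cc2ccccc2)COC1=O)[C@H](c1cc(OC)c(OC)c(OC)c1)OCc1cc(OC)c(O[Si](C(C)C)(C(C)C)C(C)C)c(OC)c1 | intermediate
14 | tert-butyl (3S,4R)-4-{[3,5-dimethoxy-4-(triisopropylsilyloxy)benzyl]oxy}-3-(hydroxymethyl)-4-(3,4,5-trimethoxyphenyl)butanoate | CC(C)(C)OC(=O)C[C@@H](CO)[C@H](c1cc(OC)c(OC)c(OC)c1)OCc1cc(OC)c(O[Si](C(C)C)(C(C)C)C(C)C)c(OC)c1 | intermediate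
15 | tert-butyl (3S,4R)-3-[(tert-butyldimethylsilyloxy)methyl]-4-{[3,5-dimethoxy-4-(triisopropylsilyloxy)benzyl]oxy}-4-(3,4,5-trimethoxyphenyl)butanoate | CC(C)(C)OC(=O)C[C@@H](CO[Si](C)(C)C(C)(C)C)[C@H](c1cc(OC)c(OC)c(OC)c1)OCc1cc(OC)c(O[Si](C(C)C)(C(C)C)C(C)C)c(OC)c1 | intermediate
16 | tert-butyl (3S,4R)-3-[(tert-butyldimethylsilyloxy)methyl]-4-{[3,5-dimethoxy-4-(triisopropylsilyloxy)benzyl]oxy}-2-(trifluoroacetyl)-4-(3,4,5-trimethoxyphenyl)butanoate (C2 unassigned, present as its enolate) | CC(C)(C)OC(=O)C(C(=O)C(F)(F)F)[C@@H](CO[Si](C)(C)C(C)(C)C)[C@H](c1cc(OC)c(OC)c(OC)c1)OCc1cc(OC)c(O[Si](C(C)C)(C(C)C)C(C)C)c(OC)c1 | intermediate (not isolated)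
17 | tert-butyl (3S,4R)-3-[(tert-butyldimethylsilyloxy)methyl]-2-diazo-4-{[3,5-dimethoxy-4-(triisopropylsilyloxy)benzyl]oxy}-4-(3,4,5-trimethoxyphenyl)butanoate | CC(C)(C)OC(=O)C(=[N+]=[N-])[C@@H](CO[Si](C)(C)C(C)(C)C)[C@H](c1cc(OC)c(OC)c(OC)c1)OCc1cc(OC)c(O[Si](C(C)C)(C(C)C)C(C)C)c(OC)c1 | intermediate
18 | tert-butyl (2R,3S,4S,5R)-4-[(tert-butyldimethylsilyloxy)methyl]-2-[3,5-dimethoxy-4-(triisopropylsilyloxy)phenyl]-5-(3,4,5-trimethoxyphenyl)tetrahydrofuran-3-carboxylate (2,3-cis, 3,4-cis, 4,5-trans) | COc1cc([C@@H]2O[C@@H](c3cc(OC)c(OC)c(OC)c3)[C@H](CO[Si](C)(C)C(C)(C)C)[C@@H]2C(=O)OC(C)(C)C)cc(OC)c1O[Si](C(C)C)(C(C)C)C(C)C | intermediate (not isolated)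
19 | tert-butyl (2R,3R,4S,5R)-4-[(tert-butyldimethylsilyloxy)methyl]-2-[3,5-dimethoxy-4-(triisopropylsilyloxy)phenyl]-5-(3,4,5-trimethoxyphenyl)tetrahydrofuran-3-carboxylate (all-trans) | COc1cc([C@@H]2O[C@@H](c3cc(OC)c(OC)c(OC)c3)[C@H](CO[Si](C)(C)C(C)(C)C)[C@H]2C(=O)OC(C)(C)C)cc(OC)c1O[Si](C(C)C)(C(C)C)C(C)C | intermediate
20 | {(2R,3S,4S,5R)-4-[(tert-butyldimethylsilyloxy)methyl]-2-[3,5-dimethoxy-4-(triisopropylsilyloxy)phenyl]-5-(3,4,5-trimethoxyphenyl)tetrahydrofuran-3-yl}methanol | COc1cc([C@@H]2O[C@@H](c3cc(OC)c(OC)c(OC)c3)[C@H](CO[Si](C)(C)C(C)(C)C)[C@H]2CO)cc(OC)c1O[Si](C(C)C)(C(C)C)C(C)C | intermediate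
21 | 4-[(2R,3S,4S,5R)-3,4-bis(hydroxymethyl)-5-(3,4,5-trimethoxyphenyl)tetrahydrofuran-2-yl]-2,6-dimethoxyphenol | COc1cc([C@@H]2O[C@@H](c3cc(OC)c(OC)c(OC)c3)[C@H](CO)[C@H]2CO)cc(OC)c1O | target

## Step count and least certain steps

Total: 12 steps. Longest linear sequence: 10 steps (steps 1–3, then 6–12, counted from 1); the branch that starts from 5 runs over 9 steps.

Step 10 (key step).
- What may go wrong: the carbenoid may discriminate poorly between the two diastereotopic hydrogens on C2, and whether the (S)-configured catalyst is the matched partner of the C4/C5 centres cannot be predicted with confidence. Insertion with the syringyl ring syn to the C5 aryl group would then contribute. 1,2-Hydride migration from C4 or attack on the ortho position of the trimethoxyphenyl ring could also erode the material balance.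
- Fallback (thermodynamic instead of kinetic control of C2): it sets out from 17 and returns at 21. The insertion and base treatment are run as before, and the crude ester mixture, which then contains the C2-epimeric ester F1, is treated with KHF2 in MeOH. This removes only the aryl silyl group and gives the free phenol F2 (and its all-trans counterpart). Catalytic camphorsulfonic acid in CH2Cl2 should then open C2–O1 reversibly through the para-quinone methide, the known epimerisation mode of para-hydroxybenzylic ether centres in lignans. Reclosure by the C5 hydroxyl under equilibrium conditions should funnel the material into the all-trans phenol ester F3. C5 cannot ionise this way because its arene has no free hydroxyl, and C3 and C4 are untouched. LiAlH4 reduction gives the phenolic mono-silyl diol F4, and TBAF/AcOH returns the material to the route at 21.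

Step 6.
- What may go wrong: rearrangement or self-condensation of the electron-rich imidate may outrun transfer to the hindered secondary benzylic alcohol. Acid-triggered ionisation at C5, or loss of the tert-butyl group with lactonisation, may also set in.
- Fallback (reductive etherification instead of cationic benzyl transfer): it sets out from 12 and returns at 13. 12 is converted with TMSCl and imidazole into the trimethylsilyl ether F5. F5 and aldehyde 2 are then combined with Et3SiH and catalytic TMSOTf in CH2Cl2 at −78 °C, so that the mixed silyl acetal collapses to an oxocarbenium ion and is reduced to 13. This variant also makes steps 2 and 3 unnecessary.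

Step 9.
- What may go wrong: C-trifluoroacetylation of the hindered, β-branched ester enolate may be incomplete, and the labile trifluoroacetyl intermediate may cleave before diazo transfer, so that 15 is returned.
- Fallback (isolable β-keto ester, debenzoylative transfer): it sets out from 15 and returns at 17. The enolate of 15 (LiN(iPr)2, THF, −78 °C) is acylated with N-benzoylimidazole to the α-benzoyl ester F6, which can be purified. Treatment of F6 with 4-nitrobenzenesulfonyl azide and DBU in CH2Cl2 should transfer the diazo group with loss of the benzoyl group and give 17.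

Step 7.
- What may go wrong: the new primary alkoxide may lactonise onto the tert-butyl ester. Hydride may also attack the ring carbonyl of the auxiliary, because the acyl carbon is flanked by a branched centre.
- Fallback (hydrolysis, then chemoselective reduction of the acid): it sets out from 13 and returns at 14. LiOH/H2O2 in THF–H2O at 0 °C removes the auxiliary and gives the carboxylic acid F7 (the hindered aryl silyl ether should survive brief exposure). BH3·SMe2 in THF at 0 °C then reduces the acid in the presence of the tert-butyl ester to 14.

## Further compounds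

F1 | step 10 | tert-butyl (2S,3R,4S,5R)-4-[(tert-butyldimethylsilyloxy)methyl]-2-[3,5-dimethoxy-4-(triisopropylsilyloxy)phenyl]-5-(3,4,5-trimethoxyphenyl)tetrahydrofuran-3-carboxylate (C2 epimer of 19) | COc1cc([C@H]2O[C@@H](c3cc(OC)c(OC)c(OC)c3)[C@H](CO[Si](C)(C)C(C)(C)C)[C@H]2C(=O)OC(C)(C)C)cc(OC)c1O[Si](C(C)C)(C(C)C)C(C)C
F2 | step 10 | tert-butyl (2S,3R,4S,5R)-4-[(tert-butyldimethylsilyloxy)methyl]-2-(4-hydroxy-3,5-dimethoxyphenyl)-5-(3,4,5-trimethoxyphenyl)tetrahydrofuran-3-carboxylate | COc1cc([C@H]2O[C@@H](c3cc(OC)c(OC)c(OC)c3)[C@H](CO[Si](C)(C)C(C)(C)C)[C@H]2C(=O)OC(C)(C)C)cc(OC)c1O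
F3 | step 10 | tert-butyl (2R,3R,4S,5R)-4-[(tert-butyldimethylsilyloxy)methyl]-2-(4-hydroxy-3,5-dimethoxyphenyl)-5-(3,4,5-trimethoxyphenyl)tetrahydrofuran-3-carboxylate (all-trans) | COc1cc([C@@H]2O[C@@H](c3cc(OC)c(OC)c(OC)c3)[C@H](CO[Si](C)(C)C(C)(C)C)[C@H]2C(=O)OC(C)(C)C)cc(OC)c1O
F4 | step 10 | 4-{(2R,3S,4S,5R)-4-[(tert-butyldimethylsilyloxy)methyl]-3-(hydroxymethyl)-5-(3,4,5-trimethoxyphenyl)tetrahydrofuran-2-yl}-2,6-dimethoxyphenol | COc1cc([C@@H]2O[C@@H](c3cc(OC)c(OC)c(OC)c3)[C@H](CO[Si](C)(C)C(C)(C)C)[C@H]2CO)cc(OC)c1O
F5 | step 6 | tert-butyl (3R,4R)-3-{[(4R)-4-benzyl-2-oxo-1,3-oxazolidin-3-yl]carbonyl}-4-(3,4,5-trimethoxyphenyl)-4-(trimethylsilyloxy)butanoate | CC(C)(C)OC(=O)C[C@@H](C(=O)N1[C@H](Cc2ccccc2)COC1=O)[C@H](c1cc(OC)c(OC)c(OC)c1)O[Si](C)(C)C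
F6 | step 9 | tert-butyl (3S,4R)-2-benzoyl-3-[(tert-butyldimethylsilyloxy)methyl]-4-{[3,5-dimethoxy-4-(triisopropylsilyloxy)benzyl]oxy}-4-(3,4,5-trimethoxyphenyl)butanoate (C2 epimers) | CC(C)(C)OC(=O)C(C(=O)c1ccccc1)[C@@H](CO[Si](C)(C)C(C)(C)C)[C@H](c1cc(OC)c(OC)c(OC)c1)OCc1cc(OC)c(O[Si](C(C)C)(C(C)C)C(C)C)c(OC)c1
F7 | step 7 | (2R)-4-tert-butoxy-2-[(R)-{[3,5-dimethoxy-4-(triisopropylsilyloxy)benzyl]oxy}(3,4,5-trimethoxyphenyl)methyl]-4-oxobutanoic acid | CC(C)(C)OC(=O)C[C@@H](C(=O)O)[C@H](c1cc(OC)c(OC)c(OC)c1)OCc1cc(OC)c(O[Si](C(C)C)(C(C)C)C(C)C)c(OC)c1
A1 | alternative 1 | (R)-5-(3,4,5-trimethoxyphenyl)furan-2(5H)-one | O=C1O[C@@H](c2cc(OC)c(OC)c(OC)c2)C=C1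
A2 | alternative 1 | (3S,4R,5R)-3-(benzyloxymethyl)-4-[(isopropoxydimethylsilyl)methyl]-5-(3,4,5-trimethoxyphenyl)dihydrofuran-2(3H)-one (trans,trans) | O=C1O[C@@H](c2cc(OC)c(OC)c(OC)c2)[C@H](C[Si](C)(C)OC(C)C)[C@H]1COCc1ccccc1
A3 | alternative 2 | (2R,3S,4S)-3,4-bis(benzyloxymethyl)-2-(3,4,5-trimethoxyphenyl)cyclobutan-1-one (all-trans) | O=C1[C@@H](c2cc(OC)c(OC)c(OC)c2)[C@H](COCc2ccccc2)[C@H]1COCc1ccccc1
A4 | alternative 2 | (3S,4S,5R)-3,4-bis(benzyloxymethyl)-5-(3,4,5-trimethoxyphenyl)dihydrofuran-2(3H)-one (trans,trans) | O=C1O[C@@H](c2cc(OC)c(OC)c(OC)c2)[C@H](COCc2ccccc2)[C@H]1COCc1ccccc1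
A5 | alternative 3 | (2S,3S)-2-(3,4,5-trimethoxyphenyl)-3-vinyloxirane (trans) | C=C[C@@H]1O[C@H]1c1cc(OC)c(OC)c(OC)c1
A6 | alternative 3 | dimethyl 2-[4-(benzyloxy)-3,5-dimethoxybenzylidene]malonate | COC(=O)C(=Cc1cc(OC)c(OCc2ccccc2)c(OC)c1)C(=O)OC
A7 | alternative 3 | dimethyl (2S,4R,5R)-2-[4-(benzyloxy)-3,5-dimethoxyphenyl]-5-(3,4,5-trimethoxyphenyl)-4-vinyldihydrofuran-3,3(2H)-dicarboxylate (2,5-trans, 4,5-trans) | COc1cc([C@@H]2O[C@@H](c3cc(OC)c(OC)c(OC)c3)[C@H](C=C)C2(C(=O)OC)C(=O)OC)cc(OC)c1OCc1ccccc1
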